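**Retrosynthetic overview**
1. The target is a furofuran with both aryl groups exo, (1R,3aS,4R,6aS). Ring A (carrying the prenyloxyaryl group) is closed last by SN1 etherification of a benzylic alcohol obtained from a bicyclic lactol and an arylmagnesium bromide; the silyl ether on the other aryl group falls in the same pot.
2. Ring B (carrying the future phenol) comes from ring expansion of an aryl cyclopropane fused to a γ-lactone: the three-membered ring takes up formaldehyde (O–C(aryl) and C–CH2 bonds formed) to give the cis-fused tetrahydrofuran-lactone.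
3. The cyclopropane-lactone comes from catalyst-controlled intramolecular cyclopropanation of a (Z)-cinnamyl diazoacetate; the absolute configuration is set here.
4. The (Z)-allylic alcohol comes from an aryl bromide and propargyl alcohol; both aryl bromides come from catechol (O-methylation, para-bromination, then O-silylation or O-prenylation).
5. Ring order: cyclopropane and lactone together, then ring B by ring expansion, then ring A from the lactone carbon.

Assumption: Rh2(5S-MEPY)4 gives the (1R,5S)-configured bicyclic lactone from the (Z)-3-arylallyl diazoacetate as it does from the parent allyl diazoacetate; if the sense were opposite, Rh2(5R-MEPY)4 is used.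

**Route**

Step 1
Reactants: 1 benzene-1,2-diol (catechol)
Product: 2 2-methoxyphenol
Conditions: MeI (1.0 equiv), K2CO3 (1.0 equiv), acetone, reflux; 1 in 1.5-fold excess
Reagents that add atoms: iodomethane, CI
Why: Williamson O-methylation of the monophenoxide, with excess diol keeping dialkylation low.

Step 2
Reactants: 2 2-methoxyphenol
Product: 3 4-bromo-2-methoxyphenol
Conditions: NBS (1.0 equiv), MeCN, 0 °C
Reagents that add atoms: N-bromosuccinimide, O=C1CCC(=O)N1Br
Why: Electrophilic aromatic bromination goes para to the free hydroxyl, the stronger activating group.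

Step 3
Reactants: 3 4-bromo-2-methoxyphenol
Product: 4 (4-bromo-2-methoxyphenoxy)tri(propan-2-yl)silane
Conditions: i-Pr3SiCl, imidazole, DMF, rt
Reagents that add atoms: chlorotri(propan-2-yl)silane, CC(C)[Si](Cl)(C(C)C)C(C)C
Why: Silylation of the phenol gives a bulky silyl ether that keeps the ring electron-rich and survives the base, Pd, Rh-carbenoid, hydride and Grignard steps.

Step 4
Reactants: 4 (4-bromo-2-methoxyphenoxy)tri(propan-2-yl)silane; 5 prop-2-yn-1-ol
Product: 6 3-(3-methoxy-4-{[tri(propan-2-yl)silyl]oxy}phenyl)prop-2-yn-1-ol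
Conditions: Pd(PhCN)2Cl2 (3 mol %), P(t-Bu)3 (6 mol %), CuI (2 mol %), i-Pr2NH, 1,4-dioxane, rt
Reagents that add atoms: none
Why: Sonogashira coupling, with the bulky electron-rich phosphine allowing oxidative addition of the electron-rich aryl bromide at room temperature.

Step 5
Reactants: 6 3-(3-methoxy-4-{[tri(propan-2-yl)silyl]oxy}phenyl)prop-2-yn-1-ol
Product: 7 (2Z)-3-(3-methoxy-4-{[tri(propan-2-yl)silyl]oxy}phenyl)prop-2-en-1-ol
Conditions: H2 (1 atm), Pd/CaCO3 poisoned with Pb(OAc)2 (Lindlar catalyst), quinoline, EtOAc, rt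
Reagents that add atoms: none
Why: Lindlar semihydrogenation adds H2 syn and stops at the (Z)-alkene.

Step 6
Reactants: 7 (2Z)-3-(3-methoxy-4-{[tri(propan-2-yl)silyl]oxy}phenyl)prop-2-en-1-ol; 8 bromoacetyl bromide
Product: 10 (2Z)-3-(3-methoxy-4-{[tri(propan-2-yl)silyl]oxy}phenyl)prop-2-en-1-yl diazoacetate, via bromoacetate ester 9 (not isolated)
Conditions: 8 (1.3 equiv), NaHCO3, MeCN, 0 °C; then TsNHNHTs (2 equiv), DBU (5 equiv), THF, 0 °C
Reagents that add atoms: N,N'-ditosylhydrazine, Cc1ccc(cc1)S(=O)(=O)NNS(=O)(=O)c1ccc(C)cc1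
Why: O-acylation followed by diazo formation (N-alkylation of the bis-sulfonylhydrazide and base-induced loss of two sulfinates), mild enough to keep the (Z)-alkene.

Step 7
Reactants: 10 (2Z)-3-(3-methoxy-4-{[tri(propan-2-yl)silyl]oxy}phenyl)prop-2-en-1-yl diazoacetate
Product: 11 (1R,5S,6R)-6-(3-methoxy-4-{[tri(propan-2-yl)silyl]oxy}phenyl)-3-oxabicyclo[3.1.0]hexan-2-one (aryl endo)
Conditions: Rh2(5S-MEPY)4 [dirhodium tetrakis(methyl (5S)-2-oxopyrrolidine-5-carboxylate)] (1 mol %), CH2Cl2, reflux, 10 added over 10 h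
Reagents that add atoms: none
Why: Intramolecular carbenoid cyclopropanation in which syn addition to the (Z)-alkene places the aryl group endo (C6 = R) and the chiral dirhodium carboxamidate selects the alkene face (C1 = R, C5 = S).

Step 8
Reactants: 11 (1R,5S,6R)-6-(3-methoxy-4-{[tri(propan-2-yl)silyl]oxy}phenyl)-3-oxabicyclo[3.1.0]hexan-2-one; 12 formaldehyde (used as paraformaldehyde)
Product: 13 (3aS,4R,6aS)-4-(3-methoxy-4-{[tri(propan-2-yl)silyl]oxy}phenyl)tetrahydro-1H,3H-furo[3,4-c]furan-1-one (cis-fused, aryl exo)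
Conditions: Sc(OTf)3 (10 mol %), paraformaldehyde (5 equiv CH2O), 4 Å molecular sieves, ClCH2CH2Cl, 40 °C
Reagents that add atoms: none
Why: Proposed new method: Sc(OTf)3 on the lactone carbonyl polarises the C1–C6 bond of this donor–acceptor cyclopropane (p-silyloxyaryl donor, lactone acceptor), the formaldehyde oxygen attacks benzylic C6 from the rear with inversion (endo aryl of 11 becomes exo aryl, C4 of 13 = R) and the scandium enolate then closes on the O-alkylated oxocarbenium carbon, the lactone forcing cis fusion (C6a = S) while C5 of 11 (C3a of 13) is never touched and carries the absolute configuration, so the three-membered ring is enlarged to the tetrahydrofuran of ring B in a stepwise ionic (3+2) ring expansion, a benzylic-cation variant converging on the same exo isomer; closest known reaction type: Lewis acid-catalysed (3+2) annulation of 2-arylcyclopropane-1,1-diesters with aldehydes to tetrahydrofurans with inversion at the donor carbon, not shown for a single fused lactone acceptor or for formaldehyde.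

Step 9
Reactants: 13 (3aS,4R,6aS)-4-(3-methoxy-4-{[tri(propan-2-yl)silyl]oxy}phenyl)tetrahydro-1H,3H-furo[3,4-c]furan-1-one
Product: 14 (3aS,4R,6aS)-4-(3-methoxy-4-{[tri(propan-2-yl)silyl]oxy}phenyl)tetrahydro-1H,3H-furo[3,4-c]furan-1-ol (both C1 epimers)
Conditions: i-Bu2AlH (1.1 equiv), CH2Cl2, −78 °C; aqueous potassium sodium tartrate
Reagents that add atoms: none
Why: Partial reduction of the γ-lactone stops at the lactol because the tetrahedral aluminate is stable at −78 °C; no existing stereocenter is touched and the hemiacetal carbon is an inconsequential mixture.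

Step 10
Reactants: 3 4-bromo-2-methoxyphenol; 15 1-bromo-3-methylbut-2-ene
Product: 16 4-bromo-2-methoxy-1-[(3-methylbut-2-en-1-yl)oxy]benzene
Conditions: K2CO3, acetone, rt
Reagents that add atoms: none
Why: Williamson O-alkylation of the phenoxide at the primary allylic bromide.

Step 11
Reactants: 16 4-bromo-2-methoxy-1-[(3-methylbut-2-en-1-yl)oxy]benzene; 14 (3aS,4R,6aS)-4-(3-methoxy-4-{[tri(propan-2-yl)silyl]oxy}phenyl)tetrahydro-1H,3H-furo[3,4-c]furan-1-ol
Product: 18 [(2R,3S,4S)-4-{hydroxy[3-methoxy-4-(3-methylbut-2-en-1-yloxy)phenyl]methyl}-2-(3-methoxy-4-{[tri(propan-2-yl)silyl]oxy}phenyl)oxolan-3-yl]methanol (both carbinol epimers), via arylmagnesium bromide 17 (not isolated)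
Conditions: 16 (3 equiv), Mg turnings, THF, 40 °C; then 14, THF, 0 °C to rt; H2O
Reagents that add atoms: none
Why: Grignard formation and addition to the ring-opened hydroxy-aldehyde form of the lactol; the new carbinol center forms as a mixture that is erased in the next step.

Step 12
Reactants: 18 [(2R,3S,4S)-4-{hydroxy[3-methoxy-4-(3-methylbut-2-en-1-yloxy)phenyl]methyl}-2-(3-methoxy-4-{[tri(propan-2-yl)silyl]oxy}phenyl)oxolan-3-yl]methanol
Product: 20 4-[(1R,3aS,4R,6aS)-4-{3-methoxy-4-[(3-methylbut-2-en-1-yl)oxy]phenyl}tetrahydro-1H,3H-furo[3,4-c]furan-1-yl]-2-methoxyphenol (the target), via silyl-protected furofuran 19 (not isolated)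
Conditions: camphorsulfonic acid (10 mol %), CH2Cl2, 0 °C; then n-Bu4NF (1.5 equiv), THF, rt
Reagents that add atoms: none
Why: Acid-promoted SN1 cyclodehydration in which the p-alkoxybenzylic cation is captured by the primary hydroxyl to close ring A with the aryl group on the convex (exo) face (C4 = R), after which fluoride cleaves the aryl silyl ether without touching the prenyl ether.

**Compound list**
1 | benzene-1,2-diol | Oc1ccccc1O | starting material
2 | 2-methoxyphenol | COc1ccccc1O | intermediate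
3 | 4-bromo-2-methoxyphenol | COc1cc(Br)ccc1O | intermediate
4 | (4-bromo-2-methoxyphenoxy)tri(propan-2-yl)silane | COc1cc(Br)ccc1O[Si](C(C)C)(C(C)C)C(C)C | intermediate
5 | prop-2-yn-1-ol | OCC#C | starting material
6 | 3-(3-methoxy-4-{[tri(propan-2-yl)silyl]oxy}phenyl)prop-2-yn-1-ol | COc1cc(C#CCO)ccc1O[Si](C(C)C)(C(C)C)C(C)C | intermediate
7 | (2Z)-3-(3-methoxy-4-{[tri(propan-2-yl)silyl]oxy}phenyl)prop-2-en-1-ol | COc1cc(/C=C\CO)ccc1O[Si](C(C)C)(C(C)C)C(C)C | intermediate
8 | bromoacetyl bromide | BrCC(Br)=O | starting material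
9 | (2Z)-3-(3-methoxy-4-{[tri(propan-2-yl)silyl]oxy}phenyl)prop-2-en-1-yl bromoacetate | COc1cc(/C=C\COC(=O)CBr)ccc1O[Si](C(C)C)(C(C)C)C(C)C | intermediate
10 | (2Z)-3-(3-methoxy-4-{[tri(propan-2-yl)silyl]oxy}phenyl)prop-2-en-1-yl diazoacetate | COc1cc(/C=C\COC(=O)C=[N+]=[N-])ccc1O[Si](C(C)C)(C(C)C)C(C)C | intermediate
11 | (1R,5S,6R)-6-(3-methoxy-4-{[tri(propan-2-yl)silyl]oxy}phenyl)-3-oxabicyclo[3.1.0]hexan-2-one | O=C1OC[C@H]2[C@@H](c3ccc(O[Si](C(C)C)(C(C)C)C(C)C)c(OC)c3)[C@@H]12 | intermediate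
12 | formaldehyde (as paraformaldehyde) | C=O | starting material
13 | (3aS,4R,6aS)-4-(3-methoxy-4-{[tri(propan-2-yl)silyl]oxy}phenyl)tetrahydro-1H,3H-furo[3,4-c]furan-1-one | COc1cc([C@@H]2OC[C@@H]3[C@H]2COC3=O)ccc1O[Si](C(C)C)(C(C)C)C(C)C | intermediate
14 | (3aS,4R,6aS)-4-(3-methoxy-4-{[tri(propan-2-yl)silyl]oxy}phenyl)tetrahydro-1H,3H-furo[3,4-c]furan-1-ol (C1 epimers) | COc1cc([C@@H]2OC[C@@H]3[C@H]2COC3O)ccc1O[Si](C(C)C)(C(C)C)C(C)C | intermediate
15 | 1-bromo-3-methylbut-2-ene | CC(C)=CCBr | starting material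
16 | 4-bromo-2-methoxy-1-[(3-methylbut-2-en-1-yl)oxy]benzene | COc1cc(Br)ccc1OCC=C(C)C | intermediate
17 | bromo{3-methoxy-4-[(3-methylbut-2-en-1-yl)oxy]phenyl}magnesium | COc1cc([Mg]Br)ccc1OCC=C(C)C | intermediate
18 | [(2R,3S,4S)-4-{hydroxy[3-methoxy-4-(3-methylbut-2-en-1-yloxy)phenyl]methyl}-2-(3-methoxy-4-{[tri(propan-2-yl)silyl]oxy}phenyl)oxolan-3-yl]methanol (carbinol epimers) | COc1cc([C@@H]2OC[C@@H](C(O)c3ccc(OCC=C(C)C)c(OC)c3)[C@H]2CO)ccc1O[Si](C(C)C)(C(C)C)C(C)C | intermediate
19 | (1R,3aS,4R,6aS)-1-(3-methoxy-4-{[tri(propan-2-yl)silyl]oxy}phenyl)-4-{3-methoxy-4-[(3-methylbut-2-en-1-yl)oxy]phenyl}tetrahydro-1H,3H-furo[3,4-c]furan | COc1cc([C@@H]2OC[C@@H]3[C@H]2CO[C@H]3c2ccc(OCC=C(C)C)c(OC)c2)ccc1O[Si](C(C)C)(C(C)C)C(C)C | intermediate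
20 | 4-[(1R,3aS,4R,6aS)-4-{3-methoxy-4-[(3-methylbut-2-en-1-yl)oxy]phenyl}tetrahydro-1H,3H-furo[3,4-c]furan-1-yl]-2-methoxyphenol | COc1cc([C@@H]2OC[C@@H]3[C@H]2CO[C@H]3c2ccc(OCC=C(C)C)c(OC)c2)ccc1O | target

**Totals**
Total step count: 12. Longest linear sequence: 11 steps (steps 1 to 9, then 11 and 12); step 10 is the side branch.

**Three steps most likely to fail**

Step 8 (the new ring expansion). Risks are hydroxymethylation of the electron-rich arene by activated formaldehyde, elimination of the ring-opened zwitterion to a styryl lactone, low reactivity of the single-acceptor cyclopropane, and exo/endo leakage if the benzylic C–O bond re-ionises. The fallback uses known chemistry, sets out from 7 and 17, and comes back at 19. Arylmagnesium bromide 17 is added to prop-2-enal (THF, −78 °C) to give racemic 1-{3-methoxy-4-[(3-methylbut-2-en-1-yl)oxy]phenyl}prop-2-en-1-ol F1. A Sharpless kinetic resolution (Ti(Oi-Pr)4, L-(+)-diisopropyl tartrate, t-BuOOH 0.55 equiv, 4 Å sieves, CH2Cl2, −20 °C) epoxidises the (R)-alcohol to the anti epoxy alcohol (S)-{3-methoxy-4-[(3-methylbut-2-en-1-yl)oxy]phenyl}[(2R)-oxiran-2-yl]methanol F2. Alcohol 7 is converted (CBr4, PPh3, CH2Cl2, 0 °C) into {4-[(1Z)-3-bromoprop-1-en-1-yl]-2-methoxyphenoxy}tri(propan-2-yl)silane F3, which O-alkylates F2 (NaH, THF, 0 °C) to give the epoxy ether (2R)-2-[(S)-{3-methoxy-4-[(3-methylbut-2-en-1-yl)oxy]phenyl}{[(2Z)-3-(3-methoxy-4-{[tri(propan-2-yl)silyl]oxy}phenyl)prop-2-en-1-yl]oxy}methyl]oxirane F4. Cp2TiCl (trivalent titanium, from Cp2TiCl2 and Zn, THF, rt) opens the epoxide to the β-titanoxy radical, which cyclises 5-exo onto the styrene (2,3-trans, ring fusion cis). Iodine quench and displacement of the benzylic iodide by the titanium alkoxide close the second ring and give 19, which is desilylated as in step 12. The carbinol center of F2 fixes the absolute configuration, and the alkene geometry of F3 is irrelevant.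

Step 12 (SN1 ring closure). Risks are partial formation of the endo-aryl epimer, acid-induced epimerisation of the existing benzylic ether, and Friedel–Crafts closure to an aryltetralin. The fallback sets out from 14 and comes back at 19. Lactol 14 is condensed with benzenesulfinic acid (CaCl2, CH2Cl2, rt) to the anomeric sulfone (3aS,4R,6aS)-1-(benzenesulfonyl)-4-(3-methoxy-4-{[tri(propan-2-yl)silyl]oxy}phenyl)tetrahydro-1H,3H-furo[3,4-c]furan F5. Arylmagnesium bromide 17 is transmetalated with ZnBr2 to bromo{3-methoxy-4-[(3-methylbut-2-en-1-yl)oxy]phenyl}zinc F6, which displaces the sulfinate through the bicyclic oxocarbenium ion (THF, rt). The carbon nucleophile enters from the convex face, so the aryl group is delivered exo directly and no benzylic cation or acid is needed; 19 is then desilylated with n-Bu4NF.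

Step 4 (Sonogashira coupling of an electron-rich aryl bromide with propargyl alcohol). Risks are slow oxidative addition and alkyne homocoupling. The fallback sets out from 4 and comes back at 7, bypassing 6. Bromine–lithium exchange on 4 (n-BuLi, THF, −78 °C) and quench with DMF give 3-methoxy-4-{[tri(propan-2-yl)silyl]oxy}benzaldehyde F7. Still–Gennari olefination (methyl bis(2,2,2-trifluoroethoxy)phosphorylacetate, KN(SiMe3)2, 18-crown-6, THF, −78 °C) gives methyl (2Z)-3-(3-methoxy-4-{[tri(propan-2-yl)silyl]oxy}phenyl)prop-2-enoate F8. Reduction with i-Bu2AlH (CH2Cl2, −78 °C) gives 7 with the (Z)-geometry set by the olefination and not by hydrogenation.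

**Further compounds**
F1 | step 8 | 1-{3-methoxy-4-[(3-methylbut-2-en-1-yl)oxy]phenyl}prop-2-en-1-ol (racemic) | COc1cc(C(O)C=C)ccc1OCC=C(C)C
F2 | step 8 | (S)-{3-methoxy-4-[(3-methylbut-2-en-1-yl)oxy]phenyl}[(2R)-oxiran-2-yl]methanol | COc1cc([C@H](O)[C@H]2CO2)ccc1OCC=C(C)C
F3 | step 8 | {4-[(1Z)-3-bromoprop-1-en-1-yl]-2-methoxyphenoxy}tri(propan-2-yl)silane | COc1cc(/C=C\CBr)ccc1O[Si](C(C)C)(C(C)C)C(C)C
F4 | step 8 | (2R)-2-[(S)-{3-methoxy-4-[(3-methylbut-2-en-1-yl)oxy]phenyl}{[(2Z)-3-(3-methoxy-4-{[tri(propan-2-yl)silyl]oxy}phenyl)prop-2-en-1-yl]oxy}methyl]oxirane | COc1cc([C@H](OC/C=C\c2ccc(O[Si](C(C)C)(C(C)C)C(C)C)c(OC)c2)[C@H]3CO3)ccc1OCC=C(C)C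
F5 | step 12 | (3aS,4R,6aS)-1-(benzenesulfonyl)-4-(3-methoxy-4-{[tri(propan-2-yl)silyl]oxy}phenyl)tetrahydro-1H,3H-furo[3,4-c]furan | COc1cc([C@@H]2OC[C@@H]3[C@H]2COC3S(=O)(=O)c4ccccc4)ccc1O[Si](C(C)C)(C(C)C)C(C)C
F6 | step 12 | bromo{3-methoxy-4-[(3-methylbut-2-en-1-yl)oxy]phenyl}zinc | COc1cc([Zn]Br)ccc1OCC=C(C)C
F7 | step 4 | 3-methoxy-4-{[tri(propan-2-yl)silyl]oxy}benzaldehyde | COc1cc(C=O)ccc1O[Si](C(C)C)(C(C)C)C(C)C
F8 | step 4 | methyl (2Z)-3-(3-methoxy-4-{[tri(propan-2-yl)silyl]oxy}phenyl)prop-2-enoate | COc1cc(/C=C\C(=O)OC)ccc1O[Si](C(C)C)(C(C)C)C(C)C
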